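(The constants were drawn at random within sensible limits; the result is computed.)

**The task.** I started with teal. Substrate D binds catalyst G to form D.G, D.G releases J and gives G back, and J crystallises as X above its solubility.

| setting | grey | teal | green |
|---|---|---|---|
| D | 0.50 mM | 0.50 mM | 0.50 mM |
| G | 8.0 µM | 8.0 µM | 8.0 µM |
| temperature | −5 °C | −35 °C | 25 °C |
| time | 1.0 min | 1.0 min | 1.0 min |

    D.G ⇌ G + J (K1 = 0.00104 M, k1 = 1.26 s⁻¹, Ea1 = 72.0 kJ mol⁻¹, ΔH1 = −7.00 kJ mol⁻¹)
    X ⇌ J, rate k2*(cs2 - [J]) while solid is left; crystals form when [J] > cs2 (cs2 = 0.39 mM, k2 = 0.119 s⁻¹)
    D + G → D.G (k3 = 6910 M⁻¹ s⁻¹, Ea3 = 14.0 kJ mol⁻¹)
    (constants at 25 °C)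

- what is said of J includes X
- X is a solid; its amount is given per volume of the solution
- the list of constants is for 25 °C, to be carried to other temperatures by the activation energies and enthalpies

* the flask that comes out highest in amount of J, in percent of the D charged, or "all alike" when all lie within 1.5 percentage points (grey / teal / green / all alike)
* J at the end, in percent of the D charged, grey
* J at the end, in percent of the D charged, teal
* J at the end, in percent of the D charged, green

**The order.** I looked for the one concentration that sets the order of the rate in teal, the coldest flask. I divided the constants by their speed-up factors, 4.1 for uptake and 1500 for release. With D at its charge, G then loads in about 1.20 s, while a D.G needs about 19.9 min to release. Because a release takes far longer than a loading, I took D.G as the resting state and release as the rate-limiting step for teal. The rate in teal therefore follows D.G, which I took to be close to the charge of G, and is zero order in D while that lasts.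

**Upper bound.** Let k be the release constant at the flask's temperature, c the charge of G, a the charge of D and t the time. D.G cannot exceed c, and the back step only subtracts, so J cannot exceed k·c·t/a as a share of D charged. For teal this came to 0.0803%. I called this J, made if every G sat as D.G from the first moment, the turnover ceiling.

**Lower bound.** While D.G fills, teal loses about one loading time of release. As an estimated floor, setting the back step aside, I allowed no release at all for 2 loading times, which gave 0.0771% for teal.

**The forecast.** The forecast chose green, with 4.5% in grey, 0.079% in teal (range 0.07% to 0.09%) and 69% in green, holding that when cold “the catalyst sits saturated”. Its teal value lay lower than my ceiling and higher than my floor.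

**The number.** The simulation put green highest, with 4.52% in grey, 0.0786% in teal and 68.9% in green. Teal landed lower than the ceiling and higher than the floor, with D.G at 99.9% of the catalyst charged. Green, at the temperature of the listed constants, has a turnover ceiling of 121%, more than the whole charge of D. Green reached 0.569 of that ceiling, while its D.G went from 64.6% of the catalyst at 0.500 min to 53.9% at 1.00 min.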